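The data were generated by integration for substances that don't exist, noise included.

1.0 h is the time the flask gets; the elm run, charged with less other conformer, was followed just as long.

| setting | elm | flask |
|---|---|---|
| substrate | 2.3 M | 2.3 M |
| other conformer | 1.1 M | 2.30 M |
| remark | run made earlier |  |
| time |  | 1.0 h |

elm run (percent of the substrate and other conformer together charged)

| time / min | over-reaction product / % | other conformer / % | target / % |
|---|---|---|---|
| 5.00 | 12.9 | 32.0 | 4.1 |
| 10.0 | 27.3 | 30.2 | 3.8 |
| 15.0 | 41.5 | 28.1 | 2.5 |
| 30.0 | 68.0 | 19.2 | 1.7 |
| 60.0 | 89.2 | 7.5 | 0.5 |

(scatter of a reading: 0.5 percentage points)

* the over-reaction product in the flask at 1.0 h, as a percentage of the substrate and other conformer together charged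
* the other conformer in the flask at 1.0 h, as a percentage of the substrate and other conformer together charged

- the numbers in the tables scatter by 0.5 percentage points (one standard deviation)
- on the list of suspects stand: substrate <-> other conformer; substrate -> target; other conformer -> isomer of the product A; target <-> isomer of the product A; target <-> isomer of the product B; target -> over-reaction product

Late in the elm run the other conformer falls from 19.2% at 30.0 min to 7.5% at 60.0 min. Freezing that fall gives 0.0313 min⁻¹, the late decay constant of the other conformer: the logarithm of the drop over the time it took. Held for 1.0 h, it leaves 15.3% of any conformer charged. Elm's charge was 32.4% other conformer, which accounts for 4.96% of the charge. The remaining 2.5 percentage points is credited to substrate, so each part of substrate charged leaves 3.79% as other conformer. Taking the steps as first-order, the flask, charged 50.0% other conformer, should hold 9.52%.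

Elm's remainder, neither over-reaction product nor other conformer, stood at 3.30%. Freezing that as well is the weak link: it is the difference of readings that each scatter by 0.5 points. Held for the flask, it puts the over-reaction product at 87.2%.

The forecast gives 88.8% over-reaction product and 8.2% other conformer, on the ground that “Both conformers drain at similar overall rates”. This reckoning stands 1.3 points above it on the other conformer.

The flask gives 88.2% over-reaction product and 9.19% other conformer, so the forecast holds within its margins.

    substrate ⇌ other conformer (K = 8.55, k = 0.0186 min⁻¹)
    substrate → target (k = 0.0541 min⁻¹)
    other conformer → isomer of the product A (k = 0.0327 min⁻¹)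
    target ⇌ isomer of the product A (K = 0.453, k = 0.292 min⁻¹)
    target ⇌ isomer of the product B (K = 0.322, k = 0.103 min⁻¹)
    target → over-reaction product (k = 0.722 min⁻¹)

Against its own charge, the flask's other conformer stands at 18%; 0.0313 min⁻¹ held for 1.0 h leaves 15.3%, and the substrate's equal charge adds 3.79%. The flask left until 15 min takes the same reckoning. There 0.0313 min⁻¹ leaves 62.5% of the charged conformer, and elm's 28.1% at 15.0 min credits 11.6% per part of substrate charged, so equal shares give 37.1%. That flask holds 36.1% other conformer.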